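**Retrosynthetic overview**
- The last C–C disconnection is C2–C1' of the (2S)-flavanone. It is made by catalytic asymmetric conjugate arylation of a 2,3-unsubstituted chromone followed by global desilylation, so the stereocentre is formed late and never meets base.
- The strategy rests on one structural feature. O7, C7, C8, the benzylic C1''H2, C2''H=C3''(CH3) and C4'' (raised to an acyl carbon) form a seven-membered 1-benzoxepin-2(5H)-one ring on the C7–C8 edge of ring A. An olefin in that ring must be cis, and cis there equals Z in the 4-hydroxy-3-methylbut-2-enyl chain.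
- The Z-diol therefore comes from hydride opening of that lactone. The lactone comes from ring-closing metathesis (C2''=C3'') of the 7-O-methacrylate of 8-allyl-7-hydroxychromone, and the 8-allyl group comes from a Claisen shift of the 7-O-allyl ether.
- Ring order: pyranone first (enaminone cyclisation), then the temporary oxepinone (closed by RCM, opened by LiBH4). The B ring is joined to C2 last, which turns the pyranone into the chromanone.

Key step: step 6

Assumption: the facial sense of the t-BuPyOx–Pd catalyst on chromones is taken to parallel that on β-substituted cyclic enones, which makes the (R)-ligand the one for 2S. This is to be checked by CD against the (2S)-flavanone rule, and the ligand antipode exchanged if needed.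

**Step 1**
Reactants: 1 2,4-dihydroxyacetophenone; 2 allyl bromide
Product: 3 4-allyloxy-2-hydroxyacetophenone
Conditions: 2 (1.05 equiv), K2CO3 (1.1 equiv), acetone, reflux
Reagents that add atoms: allyl bromide (2), C=CCBr
Why: Williamson ether synthesis; the 2-OH is hydrogen-bonded to the acetyl carbonyl and is less acidic and less nucleophilic than the 4-OH, so one equivalent of halide should alkylate the 4-OH only.

**Step 2**
Reactants: 3 4-allyloxy-2-hydroxyacetophenone
Product: 4 (E)-1-(4-allyloxy-2-hydroxyphenyl)-3-(dimethylamino)prop-2-en-1-one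
Conditions: Me2NCH(OMe)2 (2 equiv), toluene, 100 °C
Reagents that add atoms: N,N-dimethylformamide dimethyl acetal, COC(OC)N(C)C
Why: Enaminone formation by condensation of the acidic acetyl CH3 with the amide acetal, driven by loss of two molecules of methanol, with the chelated phenol left free.

**Step 3**
Reactants: 4 (E)-1-(4-allyloxy-2-hydroxyphenyl)-3-(dimethylamino)prop-2-en-1-one
Product: 6 7-allyloxychromone, via aminochromanone 5 (not isolated)
Conditions: conc. aq. HCl, CH2Cl2, 40 °C
Reagents that add atoms: none
Why: Acid-promoted enaminone-to-chromone cyclisation (intramolecular oxa-Michael addition of the 2-OH to the protonated enaminone, then β-elimination of dimethylamine), which an aryl allyl ether tolerates.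

**Step 4**
Reactants: 6 7-allyloxychromone
Product: 8 8-allyl-7-hydroxychromone, via ortho-dienone 7 (not isolated)
Conditions: PhNEt2 (degassed), 200–210 °C, Ar; cold 1 M HCl wash
Reagents that add atoms: none
Why: Aromatic Claisen rearrangement ([3,3] shift, then tautomerisation); in 7-allyloxy benzopyranones the C7–C8 bond has the higher double-bond character, so migration should go to C8 and not C6, to be confirmed by an ortho-coupled pair of doublets for H5 and H6.

**Step 5**
Reactants: 8 8-allyl-7-hydroxychromone; 9 methacryloyl chloride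
Product: 10 8-allyl-4-oxo-4H-chromen-7-yl methacrylate
Conditions: 9 (1.2 equiv), Et3N (1.5 equiv), DMAP (5 mol %), BHT (trace), CH2Cl2, 0 °C
Reagents that add atoms: methacryloyl chloride (9), C=C(C)C(=O)Cl
Why: DMAP-catalysed O-acylation of the only hydroxyl group, an acidic phenol, under cold and short conditions that spare the resulting activated aryl ester and prevent methacrylate polymerisation.

**Step 6**
Reactants: 10 8-allyl-4-oxo-4H-chromen-7-yl methacrylate
Product: 11 chromone-fused 3-methyl-1-benzoxepin-2(5H)-one (lactone O on chromone C7, ring CH2 on chromone C8, cis ring olefin)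
Conditions: Hoveyda–Grubbs II (5 mol %, two portions), 1,4-benzoquinone (10 mol %), toluene (3 mM), 80 °C, Ar sparge
Reagents that add atoms: none
Why: Ring-closing olefin metathesis through metallacyclobutanes: the Ru carbene first exchanges with the unhindered monosubstituted allyl olefin, the new Ru alkylidene then sits on the internal allyl carbon C2'' and adds in a [2+2] sense to the 1,1-disubstituted methacrylate C=CH2 held next to it, and cycloreversion joins C2''H to the methacrylate α-carbon C3'' while the two terminal CH2 groups leave as ethylene. The closest known reactions are the RCM of 2-allylaryl acrylates to 1-benzoxepin-2(5H)-ones and of methacrylate esters to α-methyl α,β-unsaturated lactones with NHC-bearing Ru carbenes. One ring is closed, the seven-membered lactone (O7, C=O, C3'', C2'', C1'', C8, C7), by intramolecular metathesis across the C7–C8 edge of the chromone. No stereocentre is formed; the only stereo-element is the trisubstituted olefin, and the seven-membered ring allows it only as the cis isomer, with the acyl carbon and the benzylic CH2 on the same side. The step needs cyclisation ahead of allyl–allyl dimerisation, which the ortho placement of the two arms, the high dilution and the removal of ethylene secure, and it needs the allyl group to stay unconjugated (a propenyl isomer would close to a six-membered 3-methylcoumarin-type lactone), which benzoquinone as a scavenger of Ru hydrides and the absence of base secure. The chromone C2=C3 bond is a cyclic push-pull olefin and should not engage the carbene.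

**Step 7**
Reactants: 11 chromone-fused 3-methyl-1-benzoxepin-2(5H)-one
Product: 13 7-hydroxy-8-[(Z)-4-hydroxy-3-methylbut-2-enyl]chromone, via Z-enal 12 (not isolated)
Conditions: LiBH4 (1.0 equiv, 2 M in THF, slow addition), THF (no alcohol), −40 to −10 °C; then 1 M aq. HCl to pH 5–6, 0 °C
Reagents that add atoms: none
Why: Borohydride reduction of an activated aryl lactone (the type of reductive opening known for coumarin-type lactones); the leaving group is the well-stabilised phenoxide of a 7-hydroxychromone, so the lactone carbonyl is the most electrophilic site, the released enal 12 is reduced 1,2 at once, the 7-phenoxide then feeds electron density into the pyranone and shields it from hydride, and the untouched olefin carries its cis geometry over as Z.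

**Step 8**
Reactants: 13 7-hydroxy-8-[(Z)-4-hydroxy-3-methylbut-2-enyl]chromone
Product: 14 7-(tert-butyldimethylsilyloxy)-8-[(Z)-4-(tert-butyldimethylsilyloxy)-3-methylbut-2-enyl]chromone
Conditions: TBSCl (2.5 equiv), imidazole (5 equiv), DMF, 0 °C to rt
Reagents that add atoms: tert-butyldimethylsilyl chloride, CC(C)(C)[Si](C)(C)Cl
Why: Imidazole-promoted silylation of a phenol and a primary allylic alcohol, both unhindered, under conditions that leave the chromone and the olefin geometry alone.

**Step 9**
Reactants: 15 4-bromocatechol
Product: 16 4-bromo-1,2-bis(tert-butyldimethylsilyloxy)benzene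
Conditions: TBSCl (2.4 equiv), imidazole (5 equiv), DMF, rt
Reagents that add atoms: tert-butyldimethylsilyl chloride, CC(C)(C)[Si](C)(C)Cl
Why: Standard bis-silylation of a catechol, which removes both acidic protons before the organolithium step.

**Step 10**
Reactants: 16 4-bromo-1,2-bis(tert-butyldimethylsilyloxy)benzene
Product: 19 3,4-bis(tert-butyldimethylsilyloxy)phenylboronic acid, via aryllithium 17 (not isolated), via lithium triisopropyl arylborate 18 (not isolated)
Conditions: n-BuLi (1.05 equiv), THF, −78 °C; B(Oi-Pr)3 (1.5 equiv), −78 to 0 °C; 1 M aq. HCl to pH 5–6, 0 °C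
Reagents that add atoms: triisopropyl borate, CC(C)OB(OC(C)C)OC(C)C; water, O
Why: Bromine–lithium exchange followed by electrophilic borylation and mild hydrolysis; the lithiated carbon has no ortho silyloxy group, so no O-to-C silyl shift is expected at −78 °C.

**Step 11**
Reactants: 14 bis-TBS chromone; 19 3,4-bis(tert-butyldimethylsilyloxy)phenylboronic acid
Product: 20 (2S)-7-(tert-butyldimethylsilyloxy)-2-[3,4-bis(tert-butyldimethylsilyloxy)phenyl]-8-[(Z)-4-(tert-butyldimethylsilyloxy)-3-methylbut-2-enyl]chroman-4-one
Conditions: 19 (2 equiv), Pd(OCOCF3)2 (10 mol %), (R)-t-BuPyOx (12 mol %), NH4PF6 (30 mol %), H2O (5 equiv), ClCH2CH2Cl, 60 °C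
Reagents that add atoms: 3,4-bis(tert-butyldimethylsilyloxy)phenylboronic acid (19), CC(C)(C)[Si](C)(C)Oc1ccc(B(O)O)cc1O[Si](C)(C)C(C)(C)C
Why: Pd(II)-catalysed asymmetric conjugate addition of an arylboronic acid to a chromone (transmetalation, enantio-determining insertion of C2=C3 into the Ar–Pd bond, protonolysis of the Pd enolate by water); the tert-butyl group of the oxazoline blocks one face of the bound chromone so that the aryl group arrives on the face that makes C2 S, the trisubstituted side-chain olefin is too hindered to insert, and the base-free medium keeps the flavanone from opening to the chalcone.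

**Step 12**
Reactants: 20 (2S)-tetrakis-TBS flavanone
Product: 21 (2S)-2-(3,4-dihydroxyphenyl)-7-hydroxy-8-[(Z)-4-hydroxy-3-methylbut-2-enyl]chroman-4-one (CNP0205253.2)
Conditions: HF·pyridine (excess), pyridine, THF, 0 °C to rt, Ar, polypropylene flask; pH 6 phosphate buffer work-up
Reagents that add atoms: none
Why: Fluoride-driven cleavage of three aryl and one primary allylic silyl ether in a buffered, weakly acidic medium; no phenoxide is formed, so the retro-oxa-Michael opening that would racemise C2 (especially easy once the 4'-OH is free) is avoided, and the excess pyridine keeps the acidity too low to ionise the Z allylic alcohol.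

**Compound list**
1 | 2,4-dihydroxyacetophenone | CC(=O)c1ccc(O)cc1O | starting material
2 | allyl bromide | C=CCBr | starting material
3 | 4-allyloxy-2-hydroxyacetophenone | CC(=O)c1ccc(OCC=C)cc1O | intermediate
4 | (E)-1-(4-allyloxy-2-hydroxyphenyl)-3-(dimethylamino)prop-2-en-1-one | CN(C)/C=C/C(=O)c1ccc(OCC=C)cc1O | intermediate
5 | 7-allyloxy-2-(dimethylamino)chroman-4-one (racemic, not isolated) | CN(C)C1CC(=O)c2ccc(OCC=C)cc2O1 | intermediate
6 | 7-allyloxychromone | O=c1ccoc2cc(OCC=C)ccc12 | intermediate
7 | 8-allyl-8H-chromene-4,7-dione (Claisen ortho-dienone, racemic, not isolated) | O=C1C=CC2=C(OC=CC2=O)C1CC=C | intermediate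
8 | 8-allyl-7-hydroxychromone | O=c1ccoc2c(CC=C)c(O)ccc12 | intermediate
9 | methacryloyl chloride | C=C(C)C(=O)Cl | starting material
10 | 8-allyl-4-oxo-4H-chromen-7-yl methacrylate | C=C(C)C(=O)Oc1ccc2c(=O)ccoc2c1CC=C | intermediate
11 | chromone-fused 3-methyl-1-benzoxepin-2(5H)-one (lactone O on C7, ring CH2 on C8, cis ring olefin) | CC1=CCc2c(OC1=O)ccc3c(=O)ccoc23 | intermediate
12 | (Z)-4-(7-hydroxy-4-oxo-4H-chromen-8-yl)-2-methylbut-2-enal (present as lithium phenoxide, not isolated) | C/C(=C/Cc1c(O)ccc2c(=O)ccoc12)C=O | intermediate
13 | 7-hydroxy-8-[(Z)-4-hydroxy-3-methylbut-2-enyl]chromone | C/C(=C/Cc1c(O)ccc2c(=O)ccoc12)CO | intermediate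
14 | 7-(tert-butyldimethylsilyloxy)-8-[(Z)-4-(tert-butyldimethylsilyloxy)-3-methylbut-2-enyl]chromone | C/C(=C/Cc1c(O[Si](C)(C)C(C)(C)C)ccc2c(=O)ccoc12)CO[Si](C)(C)C(C)(C)C | intermediate
15 | 4-bromocatechol | Oc1ccc(Br)cc1O | starting material
16 | 4-bromo-1,2-bis(tert-butyldimethylsilyloxy)benzene | CC(C)(C)[Si](C)(C)Oc1ccc(Br)cc1O[Si](C)(C)C(C)(C)C | intermediate
17 | 3,4-bis(tert-butyldimethylsilyloxy)phenyllithium (not isolated) | [Li]c1ccc(O[Si](C)(C)C(C)(C)C)c(O[Si](C)(C)C(C)(C)C)c1 | intermediate
18 | lithium [3,4-bis(tert-butyldimethylsilyloxy)phenyl]triisopropoxyborate (not isolated) | [Li+].CC(C)O[B-](OC(C)C)(OC(C)C)c1ccc(O[Si](C)(C)C(C)(C)C)c(O[Si](C)(C)C(C)(C)C)c1 | intermediate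
19 | 3,4-bis(tert-butyldimethylsilyloxy)phenylboronic acid | CC(C)(C)[Si](C)(C)Oc1ccc(B(O)O)cc1O[Si](C)(C)C(C)(C)C | intermediate
20 | (2S)-tetrakis-TBS flavanone | C/C(=C/Cc1c(O[Si](C)(C)C(C)(C)C)ccc2c1O[C@H](c1ccc(O[Si](C)(C)C(C)(C)C)c(O[Si](C)(C)C(C)(C)C)c1)CC2=O)CO[Si](C)(C)C(C)(C)C | intermediate
21 | (2S)-2-(3,4-dihydroxyphenyl)-7-hydroxy-8-[(Z)-4-hydroxy-3-methylbut-2-enyl]chroman-4-one (CNP0205253.2) | C/C(=C/Cc1c(O)ccc2c1O[C@H](c1ccc(O)c(O)c1)CC2=O)CO | target

**Step count**
Total step count: 12 (ten in the main line, two for the boronic acid).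
Longest linear sequence: 10 steps (1 → 3 → 4 → 6 → 8 → 10 → 11 → 13 → 14 → 20 → 21).

**Steps most likely to fail**

1. **Step 7.**
   - What may go wrong: chemoselectivity may be lost through hydride attack on C2 or C4 of the pyranone before the lactone has opened, or through conjugate reduction of the enoate or enal. The geometry may also leak through reversible oxa-Michael addition of the phenoxide to the transient enal.
   - Fallback, from 8 back to 13: C4'' is brought in at the alcohol level, so no hydride meets the chromone.
   - Methallyl alcohol is added to excess diisopropyldichlorosilane (Et3N, CH2Cl2) to give chloro(diisopropyl)(2-methylallyloxy)silane F1.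
   - F1 silylates the 7-OH of 8 (imidazole, CH2Cl2) to the mixed silaketal 8-allyl-7-[diisopropyl(2-methylallyloxy)silyloxy]chromone F2.
   - Temporary silicon-tethered RCM (second-generation Ru carbene, dilute toluene) should close the nine-membered cyclic silaketal F3 with a cis ring olefin.
   - Et3N·3HF in THF then removes the silicon and gives 13.

2. **Step 6.**
   - What may go wrong: closure onto the electron-poor 1,1-disubstituted olefin may be slow. Allyl–allyl dimerisation, Ru-hydride-induced allyl migration or catalyst decay could then take over.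
   - Fallback, from 8 back to 11: the same ring and the same C=C bond are made by olefination.
   - Compound 8 is esterified with 2-(diethoxyphosphoryl)propanoic acid (EDC, DMAP, CH2Cl2) to 8-allyl-4-oxo-4H-chromen-7-yl 2-(diethoxyphosphoryl)propanoate F4.
   - The terminal olefin is cleaved (cat. OsO4, NaIO4, 2,6-lutidine, dioxane–water) to the arylacetaldehyde 4-oxo-8-(2-oxoethyl)-4H-chromen-7-yl 2-(diethoxyphosphoryl)propanoate F5.
   - An intramolecular Horner–Wadsworth–Emmons reaction under Masamune–Roush conditions (LiCl, i-Pr2NEt, MeCN, high dilution) closes lactone 11, whose ring size again allows only the cis olefin.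

3. **Step 11.**
   - What may go wrong: facial selectivity may be insufficient. Turnover may also stall through protodeboronation of the electron-rich boronic acid and loss of silyl ethers in the warm, wet, weakly acidic medium.
   - Fallback, from 14 and 16 back to 21: Lewis-acid activation, a stoichiometric aryl nucleophile and a resolution replace the asymmetric catalysis.
   - Compound 14 is converted with TBSOTf (CH2Cl2) into the 4-silyloxybenzopyrylium triflate F6.
   - The Grignard reagent 3,4-bis(tert-butyldimethylsilyloxy)phenylmagnesium bromide F7, made from 16 (Mg, THF), adds to C2 at −78 °C to give the racemic 2-aryl-4-silyloxy-2H-chromene F8.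
   - Et3N·3HF in THF removes all five silyl groups and the enol tautomerises to the racemic flavanone F9.
   - Preparative HPLC on a polysaccharide chiral phase with a slightly acidified eluent separates 21 from the (2R)-antipode F10.

**Further compounds**
F1 | step 7 | chloro(diisopropyl)(2-methylallyloxy)silane | C=C(C)CO[Si](Cl)(C(C)C)C(C)C
F2 | step 7 | 8-allyl-7-[diisopropyl(2-methylallyloxy)silyloxy]chromone | C=C(C)CO[Si](C(C)C)(C(C)C)Oc1ccc2c(=O)ccoc2c1CC=C
F3 | step 7 | chromone-fused nine-membered cyclic diisopropylsilaketal with Z ring olefin | C/C1=C/Cc2c(O[Si](C(C)C)(C(C)C)OC1)ccc3c(=O)ccoc23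
F4 | step 6 | 8-allyl-4-oxo-4H-chromen-7-yl 2-(diethoxyphosphoryl)propanoate | CCOP(=O)(OCC)C(C)C(=O)Oc1ccc2c(=O)ccoc2c1CC=C
F5 | step 6 | 4-oxo-8-(2-oxoethyl)-4H-chromen-7-yl 2-(diethoxyphosphoryl)propanoate | CCOP(=O)(OCC)C(C)C(=O)Oc1ccc2c(=O)ccoc2c1CC=O
F6 | step 11 | 4,7-bis(tert-butyldimethylsilyloxy)-8-[(Z)-4-(tert-butyldimethylsilyloxy)-3-methylbut-2-enyl]-1-benzopyrylium triflate | C/C(=C/Cc1c(O[Si](C)(C)C(C)(C)C)ccc2c(O[Si](C)(C)C(C)(C)C)cc[o+]c12)CO[Si](C)(C)C(C)(C)C.[O-]S(=O)(=O)C(F)(F)F
F7 | step 11 | 3,4-bis(tert-butyldimethylsilyloxy)phenylmagnesium bromide | Br[Mg]c1ccc(O[Si](C)(C)C(C)(C)C)c(O[Si](C)(C)C(C)(C)C)c1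
F8 | step 11 | racemic pentakis-TBS 2-aryl-4-silyloxy-2H-chromene | C/C(=C/Cc1c(O[Si](C)(C)C(C)(C)C)ccc2c1OC(c1ccc(O[Si](C)(C)C(C)(C)C)c(O[Si](C)(C)C(C)(C)C)c1)C=C2O[Si](C)(C)C(C)(C)C)CO[Si](C)(C)C(C)(C)C
F9 | step 11 | racemic 2-(3,4-dihydroxyphenyl)-7-hydroxy-8-[(Z)-4-hydroxy-3-methylbut-2-enyl]chroman-4-one | C/C(=C/Cc1c(O)ccc2c1OC(c1ccc(O)c(O)c1)CC2=O)CO
F10 | step 11 | (2R)-2-(3,4-dihydroxyphenyl)-7-hydroxy-8-[(Z)-4-hydroxy-3-methylbut-2-enyl]chroman-4-one | C/C(=C/Cc1c(O)ccc2c1O[C@@H](c1ccc(O)c(O)c1)CC2=O)CO
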